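The dihydrofuran ring is closed by forming the aryl ether bond O1–C7a in an intramolecular SNAr reaction. The key step exploits the para relationship, across benzene ring B, between C7a and C5, the carbon that bears the side chain. With C5 held as a nitrile and a nitro group on C7a, the C2 alkoxide of an open-chain 1-aryl-2-(2-nitroaryl)propanol displaces nitrite and closes the ring as the 2,3-trans isomer. The same nitro group first directs the C–H substitution that installs the C3a acetic acid unit, and the nitrile later becomes the aldehyde for the side chain. Both stereo-pairs come from Evans syn-aldol reactions with one (S)-oxazolidinone.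

Key step: step 7

Remark: the core is numbered O1, C2, C3, C3a, C4 to C7, C7a; ring A is the aryl group on C2, ring B the benzo ring, ring C the aryl group of the side chain. Compounds 1, 2, 5, 8 and 18 are assumed to be commercial.

Step 1
Reactants: 1 3-methoxy-4-nitrobenzonitrile; 2 tert-butyl chloroacetate
Product: 3 tert-butyl 2-(5-cyano-3-methoxy-2-nitrophenyl)acetate
Conditions: KOtBu (2.5 equiv), DMF, −40 °C; then aq. HCl
Reagents that add atoms: none
Why: Vicarious nucleophilic substitution of hydrogen, in which the chloroacetate carbanion adds ortho to the nitro group at the only open activated position (the para position carries the nitrile) and base-induced loss of HCl from the σ-adduct, then protonation, should give the arylacetate.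

Step 2
Reactants: 3 tert-butyl 2-(5-cyano-3-methoxy-2-nitrophenyl)acetate
Product: 4 2-(5-cyano-3-methoxy-2-nitrophenyl)acetic acid
Conditions: CF3CO2H/CH2Cl2 (1:3), rt
Reagents that add atoms: none
Why: Acidolysis of the tert-butyl ester with loss of isobutene should leave nitrile, nitro group and methyl ether untouched.

Step 3
Reactants: 4 2-(5-cyano-3-methoxy-2-nitrophenyl)acetic acid; 5 (S)-4-benzyl-1,3-oxazolidin-2-one
Product: 7 (4S)-4-benzyl-3-[2-(5-cyano-3-methoxy-2-nitrophenyl)acetyl]-1,3-oxazolidin-2-one, via mixed pivalic anhydride 6 (not isolated)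
Conditions: tBuCOCl, Et3N, THF, −20 °C; then 5, LiCl, −20 °C to rt
Reagents that add atoms: none
Why: N-Acylation of the oxazolidinone through the mixed anhydride should occur at the less hindered arylacetyl carbonyl.

Step 4
Reactants: 7 (4S)-4-benzyl-3-[2-(5-cyano-3-methoxy-2-nitrophenyl)acetyl]-1,3-oxazolidin-2-one; 8 4-(benzyloxy)-3-methoxybenzaldehyde
Product: 11 (4S)-4-benzyl-3-[(2S,3S)-3-[4-(benzyloxy)-3-methoxyphenyl]-2-(5-cyano-3-methoxy-2-nitrophenyl)-3-hydroxypropanoyl]-1,3-oxazolidin-2-one, via Z-dibutylboron enolate 9 (not isolated), via dibutylboron aldolate 10 (not isolated)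
Conditions: Bu2BOTf, iPr2NEt, CH2Cl2, −78 to 0 °C; 8, −78 to 0 °C; then pH 7 buffer, MeOH, 30% H2O2, 0 °C
Reagents that add atoms: none
Why: Evans syn-aldol reaction, in which the Z boron enolate reacts through a closed Zimmerman–Traxler chair on the enolate face opposite the benzyl group of the (S)-auxiliary, should set both new centres as (2S,3S), the syn pair that maps onto C3 and C2 of the later ring.

Step 5
Reactants: 11 (4S)-4-benzyl-3-[(2S,3S)-3-[4-(benzyloxy)-3-methoxyphenyl]-2-(5-cyano-3-methoxy-2-nitrophenyl)-3-hydroxypropanoyl]-1,3-oxazolidin-2-one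
Product: 12 3-[(1S,2R)-1-[4-(benzyloxy)-3-methoxyphenyl]-1,3-dihydroxypropan-2-yl]-5-methoxy-4-nitrobenzonitrile
Conditions: NaBH4, THF/H2O (4:1), 0 °C to rt
Reagents that add atoms: none
Why: Reductive cleavage of the N-acyl oxazolidinone by borohydride should give the primary alcohol and release the auxiliary while nitro and nitrile groups stay inert and neither stereocentre is touched.

Step 6
Reactants: 12 3-[(1S,2R)-1-[4-(benzyloxy)-3-methoxyphenyl]-1,3-dihydroxypropan-2-yl]-5-methoxy-4-nitrobenzonitrile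
Product: 13 3-[(1S,2R)-1-[4-(benzyloxy)-3-methoxyphenyl]-1-hydroxy-3-[tri(propan-2-yl)silyloxy]propan-2-yl]-5-methoxy-4-nitrobenzonitrile
Conditions: iPr3SiCl (1.05 equiv), imidazole, DMF, 0 °C to rt
Reagents that add atoms: triisopropylsilyl chloride, CC(C)[Si](Cl)(C(C)C)C(C)C
Why: Sterically controlled silylation should select the primary hydroxyl over the hindered secondary benzylic one.

Step 7
Reactants: 13 3-[(1S,2R)-1-[4-(benzyloxy)-3-methoxyphenyl]-1-hydroxy-3-[tri(propan-2-yl)silyloxy]propan-2-yl]-5-methoxy-4-nitrobenzonitrile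
Product: 15 (2S,3R)-2-[4-(benzyloxy)-3-methoxyphenyl]-7-methoxy-3-{[tri(propan-2-yl)silyl]oxymethyl}-2,3-dihydro-1-benzofuran-5-carbonitrile, via potassium alkoxide 14 (not isolated)
Conditions: KN(SiMe3)2 (1.05 equiv), THF, −78 °C; then DMF, −78 to 0 °C
Reagents that add atoms: none
Why: The base deprotonates the only free hydroxyl, and the C2 alkoxide adds to C7a, ipso to the nitro group, to give a Meisenheimer σ-complex whose charge is delocalised onto C5 and its nitrile; loss of nitrite restores the arene. The closest known reaction type is the intramolecular SNAr displacement of an activated aromatic nitro group by an alkoxide, as in the cyclisation of 2-(nitroaryl)ethanols to 2,3-dihydrobenzofurans. The dihydrofuran ring closes in the 5-exo-trig mode by attack at the ipso carbon. No stereocentre is formed: the C2–O and C3–H bonds are not broken, so the syn-aldol pair of 13 should be carried stereospecifically into the (2S,3R) trans ring. The step needs selectivity between the two oxygens and between ring positions, and it needs the acidic C3–H to stay in place: the triisopropylsilyl ether blocks the primary oxygen (which would also close a five-membered ring) and resists 1,5-silyl migration, only C7a carries a nucleofuge and it lies para to the nitrile, the nitro group is twisted out of conjugation by its two ortho substituents and so leaves readily, and one equivalent of a non-nucleophilic base at low temperature avoids carbanion chemistry.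

Step 8
Reactants: 15 (2S,3R)-2-[4-(benzyloxy)-3-methoxyphenyl]-7-methoxy-3-{[tri(propan-2-yl)silyl]oxymethyl}-2,3-dihydro-1-benzofuran-5-carbonitrile
Product: 17 (2S,3R)-2-[4-(benzyloxy)-3-methoxyphenyl]-7-methoxy-3-{[tri(propan-2-yl)silyl]oxymethyl}-2,3-dihydro-1-benzofuran-5-carbaldehyde, via N-diisobutylaluminio aldimine 16 (not isolated)
Conditions: iBu2AlH (1.3 equiv), CH2Cl2, −78 °C; then EtOAc, aq. KNaC4H4O6, rt
Reagents that add atoms: water, O
Why: Partial reduction of the aryl nitrile by one hydride transfer should stop at the N-aluminio aldimine, which is hydrolysed to the aldehyde on work-up, while silyl ether, benzyl ether and the ring stay intact.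

Step 9
Reactants: 18 2-[4-(benzyloxy)-3-methoxyphenyl]acetic acid; 5 (S)-4-benzyl-1,3-oxazolidin-2-one
Product: 20 (4S)-4-benzyl-3-{2-[4-(benzyloxy)-3-methoxyphenyl]acetyl}-1,3-oxazolidin-2-one, via mixed pivalic anhydride 19 (not isolated)
Conditions: tBuCOCl, Et3N, THF, −20 °C; then 5, LiCl, −20 °C to rt
Reagents that add atoms: none
Why: N-Acylation of the oxazolidinone through the mixed anhydride should occur at the less hindered arylacetyl carbonyl.

Step 10
Reactants: 20 (4S)-4-benzyl-3-{2-[4-(benzyloxy)-3-methoxyphenyl]acetyl}-1,3-oxazolidin-2-one; 17 (2S,3R)-2-[4-(benzyloxy)-3-methoxyphenyl]-7-methoxy-3-{[tri(propan-2-yl)silyl]oxymethyl}-2,3-dihydro-1-benzofuran-5-carbaldehyde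
Product: 23 (4S)-4-benzyl-3-[(2S,3S)-2-[4-(benzyloxy)-3-methoxyphenyl]-3-[(2S,3R)-2-[4-(benzyloxy)-3-methoxyphenyl]-7-methoxy-3-{[tri(propan-2-yl)silyl]oxymethyl}-2,3-dihydro-1-benzofuran-5-yl]-3-hydroxypropanoyl]-1,3-oxazolidin-2-one, via Z-dibutylboron enolate 21 (not isolated), via dibutylboron aldolate 22 (not isolated)
Conditions: Bu2BOTf, iPr2NEt, CH2Cl2, −78 to 0 °C; 17, −78 to 0 °C; then pH 7 buffer, MeOH, 30% H2O2, 0 °C
Reagents that add atoms: none
Why: A second Evans syn-aldol reaction under auxiliary control (Z boron enolate, Zimmerman–Traxler chair, attack opposite the benzyl group) should set the two side-chain centres as (2S,3S), the remote ring stereocentres of 17 having no say.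

Step 11
Reactants: 23 (4S)-4-benzyl-3-[(2S,3S)-2-[4-(benzyloxy)-3-methoxyphenyl]-3-[(2S,3R)-2-[4-(benzyloxy)-3-methoxyphenyl]-7-methoxy-3-{[tri(propan-2-yl)silyl]oxymethyl}-2,3-dihydro-1-benzofuran-5-yl]-3-hydroxypropanoyl]-1,3-oxazolidin-2-one
Product: 24 (1S,2R)-2-[4-(benzyloxy)-3-methoxyphenyl]-1-[(2S,3R)-2-[4-(benzyloxy)-3-methoxyphenyl]-7-methoxy-3-{[tri(propan-2-yl)silyl]oxymethyl}-2,3-dihydro-1-benzofuran-5-yl]propane-1,3-diol
Conditions: LiBH4, MeOH (1 equiv), THF, 0 °C
Reagents that add atoms: none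
Why: Reductive removal of the auxiliary by borohydride should give the 1,3-diol without touching either side-chain stereocentre.

Step 12
Reactants: 24 (1S,2R)-2-[4-(benzyloxy)-3-methoxyphenyl]-1-[(2S,3R)-2-[4-(benzyloxy)-3-methoxyphenyl]-7-methoxy-3-{[tri(propan-2-yl)silyl]oxymethyl}-2,3-dihydro-1-benzofuran-5-yl]propane-1,3-diol
Product: 25 (1S,2R)-2-[4-(benzyloxy)-3-methoxyphenyl]-1-[(2S,3R)-2-[4-(benzyloxy)-3-methoxyphenyl]-3-(hydroxymethyl)-7-methoxy-2,3-dihydro-1-benzofuran-5-yl]propane-1,3-diol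
Conditions: Bu4NF, THF, 0 °C to rt
Reagents that add atoms: none
Why: Fluoride-induced cleavage of the Si–O bond should free the primary alcohol under conditions that leave benzyl ethers and benzylic C–O bonds alone.

Step 13
Reactants: 25 (1S,2R)-2-[4-(benzyloxy)-3-methoxyphenyl]-1-[(2S,3R)-2-[4-(benzyloxy)-3-methoxyphenyl]-3-(hydroxymethyl)-7-methoxy-2,3-dihydro-1-benzofuran-5-yl]propane-1,3-diol
Product: 26 (1S,2R)-1-[(2S,3R)-2-(4-hydroxy-3-methoxyphenyl)-3-(hydroxymethyl)-7-methoxy-2,3-dihydro-1-benzofuran-5-yl]-2-(4-hydroxy-3-methoxyphenyl)propane-1,3-diol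
Conditions: H2 (1 atm), 10% Pd/C, EtOAc/MeOH, rt
Reagents that add atoms: none
Why: Hydrogenolysis of the two unhindered primary benzyl aryl ethers should be much faster in neutral medium than cleavage of the hindered secondary benzylic C–O bonds (C2–O1 and the side-chain carbinol), and no stereocentre is involved.

Compound list

1 | 3-methoxy-4-nitrobenzonitrile | COc1cc(C#N)ccc1[N+](=O)[O-] | starting material
2 | tert-butyl chloroacetate | CC(C)(C)OC(=O)CCl | starting material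
3 | tert-butyl 2-(5-cyano-3-methoxy-2-nitrophenyl)acetate | COc1cc(C#N)cc(CC(=O)OC(C)(C)C)c1[N+](=O)[O-] | intermediate
4 | 2-(5-cyano-3-methoxy-2-nitrophenyl)acetic acid | COc1cc(C#N)cc(CC(=O)O)c1[N+](=O)[O-] | intermediate
5 | (S)-4-benzyl-1,3-oxazolidin-2-one | O=C1N[C@@H](Cc2ccccc2)CO1 | starting material
6 | mixed anhydride of 4 with pivalic acid (not isolated) | COc1cc(C#N)cc(CC(=O)OC(=O)C(C)(C)C)c1[N+](=O)[O-] | intermediate
7 | (4S)-4-benzyl-3-[2-(5-cyano-3-methoxy-2-nitrophenyl)acetyl]-1,3-oxazolidin-2-one | COc1cc(C#N)cc(CC(=O)N2[C@@H](Cc3ccccc3)COC2=O)c1[N+](=O)[O-] | intermediate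
8 | 4-(benzyloxy)-3-methoxybenzaldehyde | COc1cc(C=O)ccc1OCc1ccccc1 | starting material
9 | Z-dibutylboron enolate of 7 (not isolated) | CCCCB(CCCC)O/C(=C\c1cc(C#N)cc(OC)c1[N+](=O)[O-])N1[C@@H](Cc2ccccc2)COC1=O | intermediate
10 | O-dibutylboryl aldolate of 11 (not isolated) | O=C(N1[C@@H](Cc2ccccc2)COC1=O)[C@@H](c1cc(C#N)cc(OC)c1[N+](=O)[O-])[C@H](OB(CCCC)CCCC)c1ccc(OCc2ccccc2)c(OC)c1 | intermediate
11 | (4S)-4-benzyl-3-[(2S,3S)-3-[4-(benzyloxy)-3-methoxyphenyl]-2-(5-cyano-3-methoxy-2-nitrophenyl)-3-hydroxypropanoyl]-1,3-oxazolidin-2-one | O=C(N1[C@@H](Cc2ccccc2)COC1=O)[C@@H](c1cc(C#N)cc(OC)c1[N+](=O)[O-])[C@H](O)c1ccc(OCc2ccccc2)c(OC)c1 | intermediate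
12 | 3-[(1S,2R)-1-[4-(benzyloxy)-3-methoxyphenyl]-1,3-dihydroxypropan-2-yl]-5-methoxy-4-nitrobenzonitrile | OC[C@@H](c1cc(C#N)cc(OC)c1[N+](=O)[O-])[C@H](O)c1ccc(OCc2ccccc2)c(OC)c1 | intermediate
13 | 3-[(1S,2R)-1-[4-(benzyloxy)-3-methoxyphenyl]-1-hydroxy-3-[tri(propan-2-yl)silyloxy]propan-2-yl]-5-methoxy-4-nitrobenzonitrile | CC(C)[Si](C(C)C)(C(C)C)OC[C@@H](c1cc(C#N)cc(OC)c1[N+](=O)[O-])[C@H](O)c1ccc(OCc2ccccc2)c(OC)c1 | intermediate
14 | potassium alkoxide of 13 (not isolated) | CC(C)[Si](C(C)C)(C(C)C)OC[C@@H](c1cc(C#N)cc(OC)c1[N+](=O)[O-])[C@H]([O-])c1ccc(OCc2ccccc2)c(OC)c1.[K+] | intermediate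
15 | (2S,3R)-2-[4-(benzyloxy)-3-methoxyphenyl]-7-methoxy-3-{[tri(propan-2-yl)silyl]oxymethyl}-2,3-dihydro-1-benzofuran-5-carbonitrile | COc1cc([C@H]2Oc3c(OC)cc(C#N)cc3[C@@H]2CO[Si](C(C)C)(C(C)C)C(C)C)ccc1OCc1ccccc1 | intermediate
16 | N-diisobutylaluminio aldimine of 17 (not isolated) | COc1cc([C@H]2Oc3c(OC)cc(C=N[Al](CC(C)C)CC(C)C)cc3[C@@H]2CO[Si](C(C)C)(C(C)C)C(C)C)ccc1OCc1ccccc1 | intermediate
17 | (2S,3R)-2-[4-(benzyloxy)-3-methoxyphenyl]-7-methoxy-3-{[tri(propan-2-yl)silyl]oxymethyl}-2,3-dihydro-1-benzofuran-5-carbaldehyde | COc1cc([C@H]2Oc3c(OC)cc(C=O)cc3[C@@H]2CO[Si](C(C)C)(C(C)C)C(C)C)ccc1OCc1ccccc1 | intermediate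
18 | 2-[4-(benzyloxy)-3-methoxyphenyl]acetic acid | COc1cc(CC(=O)O)ccc1OCc1ccccc1 | starting material
19 | mixed anhydride of 18 with pivalic acid (not isolated) | COc1cc(CC(=O)OC(=O)C(C)(C)C)ccc1OCc1ccccc1 | intermediate
20 | (4S)-4-benzyl-3-{2-[4-(benzyloxy)-3-methoxyphenyl]acetyl}-1,3-oxazolidin-2-one | COc1cc(CC(=O)N2[C@@H](Cc3ccccc3)COC2=O)ccc1OCc1ccccc1 | intermediate
21 | Z-dibutylboron enolate of 20 (not isolated) | CCCCB(CCCC)O/C(=C\c1ccc(OCc2ccccc2)c(OC)c1)N1[C@@H](Cc2ccccc2)COC1=O | intermediate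
22 | O-dibutylboryl aldolate of 23 (not isolated) | COc1cc([C@H]2Oc3c(OC)cc([C@@H](OB(CCCC)CCCC)[C@@H](C(=O)N4[C@@H](Cc5ccccc5)COC4=O)c4ccc(OCc5ccccc5)c(OC)c4)cc3[C@@H]2CO[Si](C(C)C)(C(C)C)C(C)C)ccc1OCc1ccccc1 | intermediate
23 | (4S)-4-benzyl-3-[(2S,3S)-2-[4-(benzyloxy)-3-methoxyphenyl]-3-[(2S,3R)-2-[4-(benzyloxy)-3-methoxyphenyl]-7-methoxy-3-{[tri(propan-2-yl)silyl]oxymethyl}-2,3-dihydro-1-benzofuran-5-yl]-3-hydroxypropanoyl]-1,3-oxazolidin-2-one | COc1cc([C@H]2Oc3c(OC)cc([C@@H](O)[C@@H](C(=O)N4[C@@H](Cc5ccccc5)COC4=O)c4ccc(OCc5ccccc5)c(OC)c4)cc3[C@@H]2CO[Si](C(C)C)(C(C)C)C(C)C)ccc1OCc1ccccc1 | intermediate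
24 | (1S,2R)-2-[4-(benzyloxy)-3-methoxyphenyl]-1-[(2S,3R)-2-[4-(benzyloxy)-3-methoxyphenyl]-7-methoxy-3-{[tri(propan-2-yl)silyl]oxymethyl}-2,3-dihydro-1-benzofuran-5-yl]propane-1,3-diol | COc1cc([C@H]2Oc3c(OC)cc([C@@H](O)[C@@H](CO)c4ccc(OCc5ccccc5)c(OC)c4)cc3[C@@H]2CO[Si](C(C)C)(C(C)C)C(C)C)ccc1OCc1ccccc1 | intermediate
25 | (1S,2R)-2-[4-(benzyloxy)-3-methoxyphenyl]-1-[(2S,3R)-2-[4-(benzyloxy)-3-methoxyphenyl]-3-(hydroxymethyl)-7-methoxy-2,3-dihydro-1-benzofuran-5-yl]propane-1,3-diol | COc1cc([C@H]2Oc3c(OC)cc([C@@H](O)[C@@H](CO)c4ccc(OCc5ccccc5)c(OC)c4)cc3[C@@H]2CO)ccc1OCc1ccccc1 | intermediate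
26 | (1S,2R)-1-[(2S,3R)-2-(4-hydroxy-3-methoxyphenyl)-3-(hydroxymethyl)-7-methoxy-2,3-dihydro-1-benzofuran-5-yl]-2-(4-hydroxy-3-methoxyphenyl)propane-1,3-diol | COc1cc([C@H]2Oc3c(OC)cc([C@@H](O)[C@@H](CO)c4ccc(O)c(OC)c4)cc3[C@@H]2CO)ccc1O | target

Total step count: 13 steps.
Longest linear sequence: 12 steps (steps 1 to 8 and 10 to 13); step 9 is a one-step side branch.

Steps most likely to fail

Step 7 (key step). The alkoxide may fragment by retro-addition with expulsion of the nitrobenzylic carbanion. Deprotonation at C3 may lead to β-elimination. Silyl migration may hand the ring closure to the primary oxygen. Displacement of nitrite may also be too slow. The fallback sets out from 13 and returns at 15, forming the same O1–C7a bond by copper catalysis instead of SNAr. The nitro group of 13 is reduced (Fe, NH4Cl, EtOH/H2O, 70 °C) to 4-amino-3-[(1S,2R)-1-[4-(benzyloxy)-3-methoxyphenyl]-1-hydroxy-3-[tri(propan-2-yl)silyloxy]propan-2-yl]-5-methoxybenzonitrile F1. Diazotisation and iodination (NaNO2, TsOH, KI, MeCN/H2O, 10 °C to rt) should give 3-[(1S,2R)-1-[4-(benzyloxy)-3-methoxyphenyl]-1-hydroxy-3-[tri(propan-2-yl)silyloxy]propan-2-yl]-4-iodo-5-methoxybenzonitrile F2. Intramolecular Ullmann etherification (CuI, 3,4,7,8-tetramethyl-1,10-phenanthroline, Cs2CO3, toluene, 90 °C) then closes the ring to 15.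

Step 4. Addition of the electron-poor, hindered boron enolate to the electron-rich aldehyde may be slow or reversible, which would cost conversion and erode syn selectivity through retro-aldol. The fallback sets out from 4 and returns at 12, building the C–C bond by acylation and the carbinol centre by chelation-controlled reduction. Acid 4 is coupled with (R)-4-benzyl-1,3-oxazolidin-2-one (tBuCOCl, Et3N, LiCl, THF) to (4R)-4-benzyl-3-[2-(5-cyano-3-methoxy-2-nitrophenyl)acetyl]-1,3-oxazolidin-2-one F3. The enantiomeric auxiliary is required because the chelated lithium enolate is acylated on the face opposite to the one used in the boron aldol. Enolisation (LiN(SiMe3)2, THF, −78 °C) and C-acylation with 4-(benzyloxy)-3-methoxybenzoyl chloride should give (4R)-4-benzyl-3-[(2S)-3-[4-(benzyloxy)-3-methoxyphenyl]-2-(5-cyano-3-methoxy-2-nitrophenyl)-3-oxopropanoyl]-1,3-oxazolidin-2-one F4. Reduction with Zn(BH4)2 (CH2Cl2/Et2O, −20 °C) through the zinc chelate should deliver (4R)-4-benzyl-3-[(2S,3S)-3-[4-(benzyloxy)-3-methoxyphenyl]-2-(5-cyano-3-methoxy-2-nitrophenyl)-3-hydroxypropanoyl]-1,3-oxazolidin-2-one F5. NaBH4 in THF/H2O then gives diol 12.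

Step 1. Addition–elimination at the nitro- or methoxy-bearing carbons by tert-butoxide or the carbanion, or self-condensation of the chloroacetate, may compete with substitution of hydrogen. The fallback sets out from 1 and returns at 3, replacing C–H substitution by cross-coupling. Reduction of 1 (Fe, NH4Cl, EtOH/H2O, 70 °C) gives 4-amino-3-methoxybenzonitrile F6. Bromination ortho to the amino group (NBS, MeCN, 0 °C) should give 4-amino-3-bromo-5-methoxybenzonitrile F7. Oxidation of the amine back to the nitro group (CF3CO3H made from H2O2–urea and (CF3CO)2O, CH2Cl2, reflux) gives 3-bromo-5-methoxy-4-nitrobenzonitrile F8. Negishi-type coupling with the Reformatsky reagent BrZnCH2CO2tBu (Pd(dba)2, P(tBu)3, THF, rt) then gives 3.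

Further compounds

F1 | step 7 | 4-amino-3-[(1S,2R)-1-[4-(benzyloxy)-3-methoxyphenyl]-1-hydroxy-3-[tri(propan-2-yl)silyloxy]propan-2-yl]-5-methoxybenzonitrile | CC(C)[Si](C(C)C)(C(C)C)OC[C@@H](c1cc(C#N)cc(OC)c1N)[C@H](O)c1ccc(OCc2ccccc2)c(OC)c1
F2 | step 7 | 3-[(1S,2R)-1-[4-(benzyloxy)-3-methoxyphenyl]-1-hydroxy-3-[tri(propan-2-yl)silyloxy]propan-2-yl]-4-iodo-5-methoxybenzonitrile | CC(C)[Si](C(C)C)(C(C)C)OC[C@@H](c1cc(C#N)cc(OC)c1I)[C@H](O)c1ccc(OCc2ccccc2)c(OC)c1
F3 | step 4 | (4R)-4-benzyl-3-[2-(5-cyano-3-methoxy-2-nitrophenyl)acetyl]-1,3-oxazolidin-2-one | COc1cc(C#N)cc(CC(=O)N2[C@H](Cc3ccccc3)COC2=O)c1[N+](=O)[O-]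
F4 | step 4 | (4R)-4-benzyl-3-[(2S)-3-[4-(benzyloxy)-3-methoxyphenyl]-2-(5-cyano-3-methoxy-2-nitrophenyl)-3-oxopropanoyl]-1,3-oxazolidin-2-one | O=C(N1[C@H](Cc2ccccc2)COC1=O)[C@@H](c1cc(C#N)cc(OC)c1[N+](=O)[O-])C(=O)c1ccc(OCc2ccccc2)c(OC)c1
F5 | step 4 | (4R)-4-benzyl-3-[(2S,3S)-3-[4-(benzyloxy)-3-methoxyphenyl]-2-(5-cyano-3-methoxy-2-nitrophenyl)-3-hydroxypropanoyl]-1,3-oxazolidin-2-one | O=C(N1[C@H](Cc2ccccc2)COC1=O)[C@@H](c1cc(C#N)cc(OC)c1[N+](=O)[O-])[C@H](O)c1ccc(OCc2ccccc2)c(OC)c1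
F6 | step 1 | 4-amino-3-methoxybenzonitrile | COc1cc(C#N)ccc1N
F7 | step 1 | 4-amino-3-bromo-5-methoxybenzonitrile | COc1cc(C#N)cc(Br)c1N
F8 | step 1 | 3-bromo-5-methoxy-4-nitrobenzonitrile | COc1cc(C#N)cc(Br)c1[N+](=O)[O-]
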